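## Retrosynthetic overview
1. The target comes from a (1S,2S)-1-aryl-2-aryloxybut-3-en-1-ol by three unmasking operations: dithiane to ketone, vinyl to CH2OH (oxidative cleavage and reduction), and removal of two silyl ethers.
2. Key disconnection C7–C8. The carbonyl carbon of veratraldehyde is joined to C8, an O-bearing carbon made nucleophilic (umpoled d1 oxyallyl anion). C8 is delivered as a (Z)-γ-aryloxyallyl-B(Ipc)2 reagent that already carries the complete second arene. This one step forms the C–C bond and sets both stereocentres (syn, 7S,8S), with the 8-O-4' ether already in place.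
3. Disconnection C7'–C8'. A 2-aryl-1,3-dithiane anion (acyl anion) opens ethylene oxide, and the dithiane then shields the ketone from s-BuLi.
4. The allyl aryl ether comes from regioselective 4-O-allylation of 5-hydroxyvanillin.
5. Rings: no ring of the target is built, since both arenes are bought. The only ring made is the temporary dithiane (formed in step 2, removed in step 5).

Assumption: the SMILES reads as (7S,8S), which is the threo (syn) isomer. C7–C9 denotes the chain on the dimethoxyphenyl ring and primed numbers denote the other arylpropanoid unit. 3,4-Dihydroxy-5-methoxybenzaldehyde is taken as a purchasable compound.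

## Route

Step 1
Reactants: 1 3,4-dihydroxy-5-methoxybenzaldehyde (5-hydroxyvanillin); 2 allyl bromide
Product: 3 3-hydroxy-5-methoxy-4-(prop-2-en-1-yloxy)benzaldehyde
Conditions: allyl bromide (1.05 equiv), NaHCO3 (1.5 equiv), DMF, 40 °C, 20 h
Reagents that add atoms: allyl bromide 2, C=CCBr
Why: The 4-OH para to the formyl group is much the more acidic phenol, so bicarbonate ionises only that site and Williamson etherification (SN2) gives the 4-O-allyl ether regioselectively.

Step 2
Reactants: 3 3-hydroxy-5-methoxy-4-(prop-2-en-1-yloxy)benzaldehyde; 4 propane-1,3-dithiol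
Product: 5 5-(1,3-dithian-2-yl)-3-methoxy-2-(prop-2-en-1-yloxy)phenol
Conditions: HS(CH2)3SH (1.1 equiv), BF3·OEt2 (0.15 equiv), CH2Cl2, 0 °C to rt
Reagents that add atoms: propane-1,3-dithiol 4, SCCCS
Why: Lewis-acid-catalysed dithioacetalisation of the aromatic aldehyde is fast and leaves the phenol and the allyl ether untouched, giving the Corey–Seebach acyl-anion precursor.

Step 3
Reactants: 5 5-(1,3-dithian-2-yl)-3-methoxy-2-(prop-2-en-1-yloxy)phenol; 6 ethylene oxide; 7 triisopropylsilyl triflate (TIPSOTf)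
Product: 10 2-[3-methoxy-4-(prop-2-en-1-yloxy)-5-(triisopropylsilyloxy)phenyl]-2-[2-(triisopropylsilyloxy)ethyl]-1,3-dithiane, via C2-lithio lithium phenoxide 8 (not isolated), via dilithium alkoxide-phenoxide 9 (not isolated)
Conditions: n-BuLi (2.1 equiv), THF, −78 to −20 °C; ethylene oxide (1.3 equiv, THF solution), −20 to 0 °C; TIPSOTf (2.3 equiv), −78 to 0 °C
Reagents that add atoms: ethylene oxide 6, C1CO1; TIPSOTf 7, CC(C)[Si](OS(=O)(=O)C(F)(F)F)(C(C)C)C(C)C
Why: In this Corey–Seebach umpolung the second equivalent of n-BuLi removes the benzylic dithiane C2–H (far more acidic than the allylic OCH2), the acyl-anion equivalent opens the epoxide by SN2, and both lithium oxides are capped in the same flask with TIPS, which is bulky enough not to migrate to a carbanion in step 4.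

Step 4 (key step)
Reactants: 10 bis-TIPS allyl aryl ether dithiane; 11 (+)-B-methoxydiisopinocampheylborane, (+)-Ipc2BOMe, from (−)-α-pinene; 12 3,4-dimethoxybenzaldehyde (veratraldehyde)
Product: 17 (1S,2S)-1-(3,4-dimethoxyphenyl)-2-{2-methoxy-6-(triisopropylsilyloxy)-4-[2-(2-triisopropylsilyloxyethyl)-1,3-dithian-2-yl]phenoxy}but-3-en-1-ol, via (Z)-3-aryloxyallyllithium 13 (not isolated), via lithium allyl(methoxy)borate 14 (not isolated), via (Z)-3-aryloxyallyl-B(Ipc)2 15 (not isolated), via O-B(Ipc)2 borinate 16 (not isolated)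
Conditions: s-BuLi (1.1 equiv), THF, −78 °C, 30 min; (+)-Ipc2BOMe (1.2 equiv), −78 °C, 1 h; BF3·OEt2 (1.5 equiv), then 12 (1.2 equiv), −78 °C, 6 h; HOCH2CH2NH2, Et2O, rt (non-oxidative work-up that spares the dithiane)
Reagents that add atoms: veratraldehyde 12, COc1ccc(C=O)cc1OC
Why: This is a Brown asymmetric (Z)-γ-alkoxyallylboration in which kinetic deprotonation of the allyl aryl ether (known for allyl 4-methoxyphenyl ether) gives the O–Li-chelated (Z)-oxyallyl anion, boron is taken up at the CH2 terminus so that the O-bearing carbon C8 becomes the nucleophile, and addition to the aldehyde through a chair Zimmerman–Traxler transition state turns the Z geometry into the syn (threo) C7/C8 relationship while the Ipc groups from (−)-α-pinene direct attack to the Re face, giving 7S,8S.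

Step 5
Reactants: 17 (1S,2S)-homoallylic alcohol dithiane
Product: 18 1-[4-{[(1S,2S)-1-(3,4-dimethoxyphenyl)-1-hydroxybut-3-en-2-yl]oxy}-3-methoxy-5-(triisopropylsilyloxy)phenyl]-3-(triisopropylsilyloxy)propan-1-one
Conditions: MeI (10 equiv), CaCO3 (5 equiv), MeCN/H2O 9:1, 45 °C
Reagents that add atoms: water, O
Why: Alkylative dithiane hydrolysis works because S-methylation creates a leaving group and the 4-alkoxyaryl-stabilised thionium ion is captured by water, under non-oxidative buffered conditions that leave the vinyl group, the electron-rich arenes, the silyl ethers and both stereocentres unchanged.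

Step 6
Reactants: 18 (1S,2S)-vinyl ketone
Product: 20 1-[4-{[(1S,2S)-1-(3,4-dimethoxyphenyl)-1,3-dihydroxypropan-2-yl]oxy}-3-methoxy-5-(triisopropylsilyloxy)phenyl]-3-(triisopropylsilyloxy)propan-1-one, via alpha-aryloxy aldehyde 19 (not isolated)
Conditions: O3, CH2Cl2/MeOH 4:1, −78 °C, stopped at consumption of 18; Me2S, −78 to 0 °C; NaBH4 (1.5 equiv), −78 °C, AcOH quench
Reagents that add atoms: ozone, [O-][O+]=O
Why: In this ozonolysis with reductive work-up the terminal alkene reacts faster than the arenes at −78 °C, aldehyde 19 is reduced in the flask before C8 can epimerise or a retro-aldol can start, and NaBH4 at −78 °C in CH2Cl2/MeOH reduces an aldehyde far faster than the deactivated 4-alkoxyaryl ketone, so no stereocentre is touched.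

Step 7
Reactants: 20 bis-TIPS diol ketone
Product: 21 1-(4-{[(1S,2S)-1-(3,4-dimethoxyphenyl)-1,3-dihydroxypropan-2-yl]oxy}-3-hydroxy-5-methoxyphenyl)-3-hydroxypropan-1-one (target)
Conditions: TBAF/AcOH (1:1, 3 equiv each), THF, 0 °C to rt
Reagents that add atoms: none
Why: Fluoride-driven desilylation (Si–F bond strength) frees the phenol and the primary alcohol, and the AcOH buffer keeps the medium near neutral, so the β-hydroxy ketone does not undergo E1cB or retro-aldol and the benzylic C7–OH does not ionise.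

## Compound list
1 | 3,4-dihydroxy-5-methoxybenzaldehyde | COc1cc(C=O)cc(O)c1O | starting material
2 | allyl bromide | C=CCBr | starting material
3 | 3-hydroxy-5-methoxy-4-(prop-2-en-1-yloxy)benzaldehyde | C=CCOc1c(O)cc(C=O)cc1OC | intermediate
4 | propane-1,3-dithiol | SCCCS | starting material
5 | 5-(1,3-dithian-2-yl)-3-methoxy-2-(prop-2-en-1-yloxy)phenol | C=CCOc1c(O)cc(C2SCCCS2)cc1OC | intermediate
6 | ethylene oxide | C1CO1 | starting material
7 | triisopropylsilyl trifluoromethanesulfonate | CC(C)[Si](OS(=O)(=O)C(F)(F)F)(C(C)C)C(C)C | starting material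
8 | C2-lithiated dithiane lithium phenoxide of 5 | C=CCOc1c(O[Li])cc(C2([Li])SCCCS2)cc1OC | intermediate
9 | dilithium salt of 5-[2-(2-hydroxyethyl)-1,3-dithian-2-yl]-3-methoxy-2-(allyloxy)phenol | C=CCOc1c(O[Li])cc(C2(CCO[Li])SCCCS2)cc1OC | intermediate
10 | 2-[3-methoxy-4-(allyloxy)-5-(TIPSO)phenyl]-2-[2-(TIPSO)ethyl]-1,3-dithiane | C=CCOc1c(O[Si](C(C)C)(C(C)C)C(C)C)cc(C2(CCO[Si](C(C)C)(C(C)C)C(C)C)SCCCS2)cc1OC | intermediate
11 | (+)-B-methoxydiisopinocampheylborane | COB([C@H]1C[C@H]2C[C@@H]([C@@H]1C)C2(C)C)[C@H]1C[C@H]2C[C@@H]([C@@H]1C)C2(C)C | starting material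
12 | 3,4-dimethoxybenzaldehyde | COc1ccc(C=O)cc1OC | starting material
13 | (Z)-3-aryloxyallyllithium from 10 | [Li]C/C=C\Oc1c(O[Si](C(C)C)(C(C)C)C(C)C)cc(C2(CCO[Si](C(C)C)(C(C)C)C(C)C)SCCCS2)cc1OC | intermediate
14 | lithium (Z)-(3-aryloxyallyl)(methoxy)diisopinocampheylborate | [Li+].CO[B-](C/C=C\Oc1c(O[Si](C(C)C)(C(C)C)C(C)C)cc(C2(CCO[Si](C(C)C)(C(C)C)C(C)C)SCCCS2)cc1OC)([C@H]1C[C@H]2C[C@@H]([C@@H]1C)C2(C)C)[C@H]1C[C@H]2C[C@@H]([C@@H]1C)C2(C)C | intermediate
15 | (Z)-(3-aryloxyallyl)diisopinocampheylborane | B(C/C=C\Oc1c(O[Si](C(C)C)(C(C)C)C(C)C)cc(C2(CCO[Si](C(C)C)(C(C)C)C(C)C)SCCCS2)cc1OC)([C@H]1C[C@H]2C[C@@H]([C@@H]1C)C2(C)C)[C@H]1C[C@H]2C[C@@H]([C@@H]1C)C2(C)C | intermediate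
16 | diisopinocampheylborinate ester of 17 | COc1ccc([C@H](OB([C@H]2C[C@H]3C[C@@H]([C@@H]2C)C3(C)C)[C@H]2C[C@H]3C[C@@H]([C@@H]2C)C3(C)C)[C@H](C=C)Oc2c(O[Si](C(C)C)(C(C)C)C(C)C)cc(C3(CCO[Si](C(C)C)(C(C)C)C(C)C)SCCCS3)cc2OC)cc1OC | intermediate
17 | (1S,2S)-1-(3,4-dimethoxyphenyl)-2-{2-methoxy-6-(TIPSO)-4-[2-(2-TIPSO-ethyl)-1,3-dithian-2-yl]phenoxy}but-3-en-1-ol | COc1ccc([C@H](O)[C@H](C=C)Oc2c(O[Si](C(C)C)(C(C)C)C(C)C)cc(C3(CCO[Si](C(C)C)(C(C)C)C(C)C)SCCCS3)cc2OC)cc1OC | intermediate
18 | 1-[4-{[(1S,2S)-1-(3,4-dimethoxyphenyl)-1-hydroxybut-3-en-2-yl]oxy}-3-methoxy-5-(TIPSO)phenyl]-3-(TIPSO)propan-1-one | COc1ccc([C@H](O)[C@H](C=C)Oc2c(O[Si](C(C)C)(C(C)C)C(C)C)cc(C(=O)CCO[Si](C(C)C)(C(C)C)C(C)C)cc2OC)cc1OC | intermediate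
19 | (2R,3S)-3-(3,4-dimethoxyphenyl)-3-hydroxy-2-{2-methoxy-6-(TIPSO)-4-[3-(TIPSO)propanoyl]phenoxy}propanal (same spatial arrangement; the C2 descriptor changes by CIP priority only) | COc1ccc([C@H](O)[C@H](C=O)Oc2c(O[Si](C(C)C)(C(C)C)C(C)C)cc(C(=O)CCO[Si](C(C)C)(C(C)C)C(C)C)cc2OC)cc1OC | intermediate
20 | 1-[4-{[(1S,2S)-1-(3,4-dimethoxyphenyl)-1,3-dihydroxypropan-2-yl]oxy}-3-methoxy-5-(TIPSO)phenyl]-3-(TIPSO)propan-1-one | COc1ccc([C@H](O)[C@H](CO)Oc2c(O[Si](C(C)C)(C(C)C)C(C)C)cc(C(=O)CCO[Si](C(C)C)(C(C)C)C(C)C)cc2OC)cc1OC | intermediate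
21 | 1-(4-{[(1S,2S)-1-(3,4-dimethoxyphenyl)-1,3-dihydroxypropan-2-yl]oxy}-3-hydroxy-5-methoxyphenyl)-3-hydroxypropan-1-one | COc1ccc([C@H](O)[C@H](CO)Oc2c(O)cc(C(=O)CCO)cc2OC)cc1OC | target

## Count and risks
Total step count: 7. Longest linear sequence: 7 steps (1 to 21); veratraldehyde 12 enters directly as a purchased compound.

**Step 4.**
- Risk: the 2,6-disubstituted aryloxy group sits axial in the chair next to two Ipc groups. The addition may therefore be slow, and Z-to-E leakage by borotropic shift could lower dr and ee.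
- Fallback: it sets out from 10 and comes back at 17.
  - Anion 13 is generated as before but quenched with 2-isopropoxy-4,4,5,5-tetramethyl-1,3,2-dioxaborolane. This gives the isolable pinacol (Z)-3-aryloxyallylboronate F1, whose geometry can be checked and purified.
  - F1 is then added to 12 in toluene at −30 °C with 5 mol % of the chiral phosphoric acid (R)-TRIP. This gives the O-pinacolboryl ether of 17 F2, which is hydrolysed on work-up to 17.
  - Stereocontrol thus moves from a chiral auxiliary on boron to a chiral Brønsted acid acting on a small achiral boronate. (R)-TRIP is my best estimate of the enantiomer needed for 7S; the antipodal catalyst is equally available if the observed sense is opposite.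

**Step 6.**
- Risk: ozone may attack the two electron-rich arenes, the aldehyde 19 is labile, and the ketone could be partly reduced.
- Fallback: it sets out from 18 and comes back at 19.
  - Dihydroxylation with OsO4 (2 mol %) and NMO in acetone/water gives the butane-1,2-diol derivative (triol) F3. It is a mixture at the new carbinol carbon, which is lost in the next operation.
  - Glycol cleavage with NaIO4 in THF/water at 0 °C gives 19. The protected phenol is inert to periodate.
  - 19 is taken at once into the −78 °C NaBH4 reduction to give 20.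

**Step 3.**
- Risk: the dianion 8 may be poorly soluble or sluggish towards the epoxide, and the double silylation may be incomplete.
- Fallback: it sets out from 5 and comes back at 10.
  - The phenol is silylated first (TIPSCl, imidazole, DMF) to give the aryl TIPS ether dithiane F4.
  - One equivalent of n-BuLi converts F4 into the monolithiated dithiane F5.
  - F5 is alkylated by SN2 with (2-iodoethoxy)triisopropylsilane, giving 10 directly. This replaces epoxide opening plus in-flask capping by alkylation with a pre-protected two-carbon halide.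

## Further compounds
F1 | step 4 | pinacol (Z)-3-aryloxyallylboronate derived from 10 | CC1(C)OB(C/C=C\Oc2c(O[Si](C(C)C)(C(C)C)C(C)C)cc(C3(CCO[Si](C(C)C)(C(C)C)C(C)C)SCCCS3)cc2OC)OC1(C)C
F2 | step 4 | O-pinacolboryl ether of 17 | COc1ccc([C@H](OB2OC(C)(C)C(C)(C)O2)[C@H](C=C)Oc2c(O[Si](C(C)C)(C(C)C)C(C)C)cc(C3(CCO[Si](C(C)C)(C(C)C)C(C)C)SCCCS3)cc2OC)cc1OC
F3 | step 6 | triol from dihydroxylation of 18 (new carbinol centre unassigned, mixture) | COc1ccc([C@H](O)[C@H](C(O)CO)Oc2c(O[Si](C(C)C)(C(C)C)C(C)C)cc(C(=O)CCO[Si](C(C)C)(C(C)C)C(C)C)cc2OC)cc1OC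
F4 | step 3 | 2-[3-methoxy-4-(allyloxy)-5-(triisopropylsilyloxy)phenyl]-1,3-dithiane | C=CCOc1c(O[Si](C(C)C)(C(C)C)C(C)C)cc(C2SCCCS2)cc1OC
F5 | step 3 | 2-lithio derivative of F4 | C=CCOc1c(O[Si](C(C)C)(C(C)C)C(C)C)cc(C2([Li])SCCCS2)cc1OC
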